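**Retrosynthetic overview**
1. The last bond is the C3–O ester, made from bicyclic alcohol 15 and trienoic acid 23 (hexanal extended by two phosphorus olefinations).
2. Ring B of 15 is elaborated on 8-ketone 7: C9–OH by enolate hydroxylation, C7=C11 by aldol addition and elimination. Ketone 7 comes from ene-dione 6 by one dissolving-metal reduction that sets C10–H and C3–OH.
3. Ring A (C1–C2–C3–C4–C5–C10) is disconnected at C4–C5. Ene-dione 6 arises by a semipinacol ring enlargement of the five-membered carbinol 5, in which C5 shifts from C3 to the selenium-bearing CH(CH3) carbon C4.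
4. The enabling feature: in ring A the oxygenated C3, the methyl-bearing methine C4 and the methyl-bearing quaternary C5 are contiguous. Without C4, ring A is a cyclopentanone (C3=O) attached to the quaternary C5 and fused to the ring B enone (C8=O, C9=C10), which is the Hajos–Parrish ketone 1.
5. Ring order: ring B comes ready-made in 1; ring A is formed last, in step 4, by enlargement of the five-membered ring C1–C2–C3–C5–C10.

Key step: step 4

Remark: locants follow eremophilane numbering in all compounds (ring A = C1–C5 and C10; ring B = C5–C10; C11 = exocyclic alkene carbon on C7, C12 = its CH2O carbon, C13 = its methyl; C14 = methyl on C5; C15 = methyl on C4). C4 is absent in 1 and is the exocyclic carbon on C3 in 3–5. β is the face of the C5 methyl, α the opposite face. Target descriptors in this numbering: 3R,4R,5R,9S,10R, 7(11)E.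

**Step 1**
Reactants: 1 (S)-Hajos–Parrish ketone; 2 ethyltriphenylphosphonium bromide
Product: 3 Z-ethylidene enone
Conditions: 2 (2.2 equiv), KOtBu (2.1 equiv), THF, 0 °C; then 1, rt; work-up with dilute aq. HCl
Reagents that add atoms: none
Why: Wittig olefination, in which the non-stabilised ylide should add to the strained, non-conjugated cyclopentanone carbonyl (C3) faster than to the vinylogous enone carbonyl (which is also masked as its dienolate under the basic conditions and restored on acidic work-up), and the kinetic oxaphosphetane places the ylide methyl syn to the bulkier quaternary C5, giving the Z alkene as in ethylidenations of 17-oxo steroids.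

**Step 2**
Reactants: 3 Z-ethylidene enone
Product: 4 α-spiro-epoxide
Conditions: mCPBA, CH2Cl2 / aq. NaHCO3, 0 °C
Reagents that add atoms: mCPBA, OOC(=O)c1cccc(Cl)c1
Why: Prilezhaev epoxidation, in which the peracid should select the electron-rich trisubstituted exocyclic alkene over the electron-poor enone and add from the α face (anti to the C5 methyl, the face from which hydride adds to C3 of 1), with syn transfer so that the Z geometry fixes the configuration of the CH(CH3) epoxide carbon C4.

**Step 3**
Reactants: 4 α-spiro-epoxide
Product: 5 hydroxy selenide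
Conditions: PhSeH, Cs2CO3 (cat.), EtOH, 60 °C, argon
Reagents that add atoms: benzeneselenol, [SeH]c1ccccc1
Why: SN2 opening of the epoxide by the selenolate at the less substituted carbon C4 with inversion, which should give the tertiary α-alcohol at C3 and the (R)-configured C4–Se centre, while the soft selenolate adds only reversibly to the β,β-disubstituted enone.

**Step 4**
Reactants: 5 hydroxy selenide
Product: 6 ene-dione
Conditions: AgBF4 on neutral Al2O3, CH2Cl2, 0 °C to rt, dark
Reagents that add atoms: none
Why: Monovalent silver binds the selenium of 5 and turns PhSe into a leaving group; as the C4–Se bond ionises, the C3–C5 bond lying anti-periplanar to it migrates from C3 to C4 and the C3 hydroxyl collapses to the ketone (semipinacol rearrangement, the selenium-mediated ring enlargement of 1-(1-selenoalkyl)cycloalkanols and the same event as the D-homoannulation of 17-hydroxy-20-substituted pregnanes). Ring A is closed by ring enlargement: the five-membered ring C1–C2–C3–C5–C10 takes up C4 through a 1,2-shift of C5, so the new ring bond is C4–C5. C4 is the only new stereocentre and is set by inversion at the selenium-bearing carbon (backside entry of C5), which should turn the (R)-selenide into the 4β-methyl ketone, while C5 migrates with retention. The step needs migration of the quaternary C5 rather than of C2, and rearrangement rather than re-closure to epoxide 4; the higher migratory aptitude of the more substituted carbon in cationoid semipinacol shifts should secure the first, and the non-basic silver conditions (no alkoxide) the second. The alumina takes up the HBF4, so that C4, now alpha to a ketone, is not equilibrated.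

**Step 5**
Reactants: 6 ene-dione
Product: 7 hydroxy ketone
Conditions: Li (excess), t-BuOH, NH3(l)/THF, −78 to −33 °C; isoprene; solid NH4Cl
Reagents that add atoms: none
Why: Dissolving-metal (Birch-type) reduction, in which the enone is reduced to its enolate with protonation of C10 from the α face (trans ring fusion, as with other angular-methyl octalones) and the C3 ketone is reduced through its ketyl to the thermodynamically favoured equatorial 3α-alkoxide (trans to the equatorial C4 methyl), the C8 enolate being protected from over-reduction until the quench.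

**Step 6**
Reactants: 7 hydroxy ketone
Product: 8 TES ether
Conditions: Et3SiCl, imidazole, DMF, 0 °C to rt
Reagents that add atoms: chlorotriethylsilane, CC[Si](Cl)(CC)CC
Why: Silylation of the only hydroxyl, with TES chosen because it can later be removed in the presence of TBS ethers.

**Step 7**
Reactants: 8 TES ether; 9 1-(tert-butyldimethylsilyloxy)propan-2-one
Product: 10 aldol adduct
Conditions: LiN(iPr)2, THF, −78 °C; then 9, −78 °C; AcOH quench at −78 °C
Reagents that add atoms: none
Why: Directed aldol addition, in which kinetic deprotonation of the trans-decal-8-one should occur at C7 (away from the ring fusion, as 3-oxo-5α-steroids enolise toward C2) and the lithium enolate adds to the activated α-silyloxy ketone 9; both new stereocentres are removed in step 8.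

**Step 8**
Reactants: 10 aldol adduct
Product: 12 E-enone, via tertiary mesylate 11 (not isolated)
Conditions: MsCl, Et3N, DMAP (cat.), CH2Cl2, 0 °C; then DBU, rt; chromatography
Reagents that add atoms: none
Why: E1cB elimination of the tertiary mesylate through the C7 enolate (aldol condensation), in which the conjugated tetrasubstituted enone is the thermodynamic alkene and the E isomer (C8 carbonyl trans to the CH2OSi group, cis to the small methyl) is expected to predominate as it does in olefinations of silyloxyacetone with carbonyl-stabilised phosphorus reagents; the minor Z isomer is removed by chromatography.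

**Step 9**
Reactants: 12 E-enone
Product: 13 9α-hydroxy enone
Conditions: KN(SiMe3)2, THF, −78 °C; 2-(phenylsulfonyl)-3-phenyloxaziridine, −78 °C; AcOH quench
Reagents that add atoms: 2-(phenylsulfonyl)-3-phenyloxaziridine, O=S(=O)(N1OC1c1ccccc1)c1ccccc1
Why: α'-Hydroxylation of an enone by oxaziridine oxidation of its enolate, in which the amide base removes the C9 proton kinetically (cross-conjugated enolate) and oxygen is delivered from the α face because the β face of C9 is blocked by the syn-axial C5 methyl, giving the equatorial 9α-alcohol, which is also the thermodynamically preferred epimer.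

**Step 10**
Reactants: 13 9α-hydroxy enone
Product: 14 9α-TBS ether
Conditions: TBSOTf, 2,6-lutidine, CH2Cl2, −78 to 0 °C
Reagents that add atoms: tert-butyldimethylsilyl triflate, CC(C)(C)[Si](C)(C)OS(=O)(=O)C(F)(F)F
Why: Silylation of the hindered secondary ketol hydroxyl with the reactive silyl triflate, leaving the enone untouched.

**Step 11**
Reactants: 14 9α-TBS ether
Product: 15 3α-alcohol
Conditions: PPTS (cat.), MeOH/CH2Cl2, 0 °C
Reagents that add atoms: none
Why: Acid-catalysed methanolysis, which should cleave the secondary triethylsilyl ether much faster than the two bulkier TBS ethers (selective desilylation by silyl size).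

**Step 12**
Reactants: 16 hexanal; 17 triethyl (E)-3-methyl-4-phosphonobut-2-enoate
Product: 18 ethyl (2E,4E)-3-methyldeca-2,4-dienoate
Conditions: LiN(SiMe3)2, THF, −78 to 0 °C
Reagents that add atoms: none
Why: Vinylogous Horner–Wadsworth–Emmons olefination, in which the new C4=C5 bond forms E and the delocalised phosphonate anion equilibrates so that the 2E,4E ester should predominate.

**Step 13**
Reactants: 18 ethyl (2E,4E)-3-methyldeca-2,4-dienoate
Product: 19 (2E,4E)-3-methyldeca-2,4-dien-1-ol
Conditions: iBu2AlH, CH2Cl2, −78 °C; aq. KNaC4H4O6 work-up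
Reagents that add atoms: none
Why: 1,2-Reduction of the conjugated ester to the allylic alcohol with the aluminium hydride at low temperature, without isomerisation of the diene.

**Step 14**
Reactants: 19 (2E,4E)-3-methyldeca-2,4-dien-1-ol; 20 ethyl (triphenylphosphoranylidene)acetate
Product: 22 ethyl (2E,4E,6E)-5-methyldodeca-2,4,6-trienoate, via dienal 21 (not isolated)
Conditions: activated MnO2, CH2Cl2, rt
Reagents that add atoms: none
Why: Tandem allylic oxidation and Wittig olefination, in which MnO2 oxidises the allylic alcohol to the dienal and the stabilised ylide traps it at once with E selectivity, so that the isomerisation-prone dienal is never isolated.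

**Step 15**
Reactants: 22 ethyl (2E,4E,6E)-5-methyldodeca-2,4,6-trienoate
Product: 23 (2E,4E,6E)-5-methyldodeca-2,4,6-trienoic acid
Conditions: LiOH, THF/MeOH/H2O, rt; then aq. HCl to pH 3, 0 °C
Reagents that add atoms: lithium hydroxide, [Li+].[OH-]
Why: Saponification of the ethyl ester followed by mild acidification, conditions under which the conjugated triene should keep its geometry.

**Step 16**
Reactants: 15 3α-alcohol; 23 (2E,4E,6E)-5-methyldodeca-2,4,6-trienoic acid
Product: 24 bis-TBS ester
Conditions: DCC, DMAP, CH2Cl2, 0 °C to rt
Reagents that add atoms: none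
Why: Steglich esterification of the only free hydroxyl, the equatorial C3 alcohol, with retention at C3.

**Step 17**
Reactants: 24 bis-TBS ester
Product: 25 target CNP0226738.2
Conditions: HF·pyridine, pyridine/THF, 0 °C to rt
Reagents that add atoms: none
Why: Fluoride-mediated desilylation under buffered, weakly acidic conditions, which should remove both TBS ethers without base, so that the C9 ketol, the E-configured hydroxymethyl enone (which cannot cyclise onto C8) and the trienoate are not isomerised.

**Compound list**
1 | (S)-Hajos–Parrish ketone, (7aS)-7a-methyl-2,3,7,7a-tetrahydro-1H-indene-1,5(6H)-dione | C[C@]12CCC(=O)C=C1CCC2=O | starting material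
2 | ethyltriphenylphosphonium bromide | CC[P+](c1ccccc1)(c1ccccc1)c1ccccc1.[Br-] | starting material
3 | Z-ethylidene enone: 1 with C3=O replaced by C3=CH–CH3, alkene methyl syn to the quaternary C5 | C/C=C1/CCC2=CC(=O)CC[C@]12C | intermediate
4 | α-spiro-epoxide of 3: epoxide oxygen on C3 anti to the C5 methyl, epoxide carbon C4 (S) with its methyl cis to C5 | C[C@@H]1O[C@@]12CCC3=CC(=O)CC[C@]23C | intermediate
5 | hydroxy selenide: C3 carries α-OH and the β-(1R)-1-(phenylselanyl)ethyl group | C[C@@H]([Se]c1ccccc1)[C@@]1(O)CCC2=CC(=O)CC[C@]12C | intermediate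
6 | ene-dione, (4aR,5R)-4a,5-dimethyl-4,4a,7,8-tetrahydronaphthalene-2,6(3H,5H)-dione (4β,5β-dimethyl, C3=O, C8=O, C9=C10) | C[C@H]1C(=O)CCC2=CC(=O)CC[C@]12C | intermediate
7 | hydroxy ketone: trans-fused 3α-hydroxy-4β,5β-dimethyl-10α-H-decalin-8-one | C[C@H]1[C@H](O)CC[C@H]2CC(=O)CC[C@]12C | intermediate
8 | TES ether: 3α-triethylsilyloxy derivative of 7 | C[C@H]1[C@H](O[Si](CC)(CC)CC)CC[C@H]2CC(=O)CC[C@]12C | intermediate
9 | 1-(tert-butyldimethylsilyloxy)propan-2-one | CC(=O)CO[Si](C)(C)C(C)(C)C | starting material
10 | aldol adduct: 8 with C(OH)(CH3)CH2OTBS on C7, mixture of diastereomers at C7 and C11 | C[C@H]1[C@H](O[Si](CC)(CC)CC)CC[C@H]2CC(=O)C(C(C)(O)CO[Si](C)(C)C(C)(C)C)C[C@]12C | intermediate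
11 | tertiary mesylate of 10 | C[C@H]1[C@H](O[Si](CC)(CC)CC)CC[C@H]2CC(=O)C(C(C)(OS(C)(=O)=O)CO[Si](C)(C)C(C)(C)C)C[C@]12C | intermediate (not isolated)
12 | E-enone: 7(11)-en-8-one with C13 methyl cis and C12H2OTBS trans to C8=O, 3α-OTES | C[C@H]1[C@H](O[Si](CC)(CC)CC)CC[C@H]2CC(=O)/C(=C(\C)CO[Si](C)(C)C(C)(C)C)C[C@]12C | intermediate
13 | 9α-hydroxy enone: 12 with equatorial OH on C9 | C[C@H]1[C@H](O[Si](CC)(CC)CC)CC[C@H]2[C@H](O)C(=O)/C(=C(\C)CO[Si](C)(C)C(C)(C)C)C[C@]12C | intermediate
14 | 9α-TBS ether of 13 | C[C@H]1[C@H](O[Si](CC)(CC)CC)CC[C@H]2[C@H](O[Si](C)(C)C(C)(C)C)C(=O)/C(=C(\C)CO[Si](C)(C)C(C)(C)C)C[C@]12C | intermediate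
15 | 3α-alcohol: 14 without the TES group | C[C@H]1[C@H](O)CC[C@H]2[C@H](O[Si](C)(C)C(C)(C)C)C(=O)/C(=C(\C)CO[Si](C)(C)C(C)(C)C)C[C@]12C | intermediate
16 | hexanal | CCCCCC=O | starting material
17 | triethyl (E)-3-methyl-4-phosphonobut-2-enoate | CCOC(=O)/C=C(\C)CP(=O)(OCC)OCC | starting material
18 | ethyl (2E,4E)-3-methyldeca-2,4-dienoate | CCCCC/C=C/C(C)=C/C(=O)OCC | intermediate
19 | (2E,4E)-3-methyldeca-2,4-dien-1-ol | CCCCC/C=C/C(C)=C/CO | intermediate
20 | ethyl (triphenylphosphoranylidene)acetate | CCOC(=O)C=P(c1ccccc1)(c1ccccc1)c1ccccc1 | starting material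
21 | (2E,4E)-3-methyldeca-2,4-dienal | CCCCC/C=C/C(C)=C/C=O | intermediate (not isolated)
22 | ethyl (2E,4E,6E)-5-methyldodeca-2,4,6-trienoate | CCCCC/C=C/C(C)=C/C=C/C(=O)OCC | intermediate
23 | (2E,4E,6E)-5-methyldodeca-2,4,6-trienoic acid | CCCCC/C=C/C(C)=C/C=C/C(=O)O | intermediate
24 | bis-TBS ester: 15 acylated at the 3α-oxygen by 23 (9α-OTBS, 12-OTBS) | C[C@H]1[C@H](OC(=O)/C=C/C=C(C)/C=C/CCCCC)CC[C@H]2[C@H](O[Si](C)(C)C(C)(C)C)C(=O)/C(=C(\C)CO[Si](C)(C)C(C)(C)C)C[C@]12C | intermediate
25 | CNP0226738.2: 3α-[(2E,4E,6E)-5-methyldodeca-2,4,6-trienoyloxy]-9α,12-dihydroxy-4β,5β-dimethyl-10α-H-eremophil-7(11)E-en-8-one | CCCCC/C=C/C(C)=C/C=C/C(=O)O[C@@H]1CC[C@H]2[C@H](O)C(=O)/C(=C(\C)CO)C[C@]2(C)[C@H]1C | target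

**Step count and risks**
Total step count: 17. Longest linear sequence: 13 steps (1 to 25 through steps 1–11, 16 and 17).

Steps most likely to fail:

1. Step 4. The ionised selenide may re-close to the epoxide, shift C2 instead of C5 or lose a proton to an alkene, and acid set free may equilibrate C4. The fallback sets out from epoxide 4 and uses a nitrogen leaving group instead of selenium. Opening at C4 with NaN3 (NH4Cl, aq. MeOH, 70 °C) should give azido alcohol F1. Staudinger reduction (PPh3, THF/H2O) should give amino alcohol F2. Nitrous acid deamination (NaNO2, aq. AcOH, 0 °C; Tiffeneau–Demjanov-type semipinacol shift of C5 with inversion at C4) comes back to the route at ene-dione 6.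

2. Step 8. The E1cB elimination may give poor control of the geometry of the new tetrasubstituted alkene and partial deconjugation. The fallback sets out from TES ether 8 and makes the alkene by olefination instead of elimination. LiN(iPr)2 and ClP(O)(OEt)2 should give enol phosphate F3. A second equivalent of LiN(iPr)2 induces the 1,3-phosphorus shift to β-keto phosphonate F4. Horner–Wadsworth–Emmons olefination of F4 with ketone 9 (NaH, THF, rt to 50 °C) comes back at E-enone 12, the geometry now being set under oxaphosphetane control.

3. Step 1. Chemoselectivity may be lost through attack of the ylide at the enone carbonyl or base-induced self-condensation of the enone. The fallback sets out from 1 and masks the enone carbonyl. Selective dithioketalisation of the enone carbonyl (ethane-1,2-dithiol, BF3·OEt2, MeOH, 0 °C) should give dithiolane F5. Wittig ethylidenation with 2 and KOtBu then gives ethylidene dithiolane F6. Alkylative hydrolysis (MeI, CaCO3, aq. MeCN, 40 °C) comes back at Z-ethylidene enone 3.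

**Further compounds**
F1 | step 4 | azido alcohol: 5 with N3 in place of SePh | C[C@@H](N=[N+]=[N-])[C@@]1(O)CCC2=CC(=O)CC[C@]12C
F2 | step 4 | amino alcohol: 5 with NH2 in place of SePh | C[C@@H](N)[C@@]1(O)CCC2=CC(=O)CC[C@]12C
F3 | step 8 | enol phosphate: C7=C8 diethyl enol phosphate of 8 | C[C@H]1[C@H](O[Si](CC)(CC)CC)CC[C@H]2CC(OP(=O)(OCC)OCC)=CC[C@]12C
F4 | step 8 | β-keto phosphonate: 8 with P(O)(OEt)2 on C7 | C[C@H]1[C@H](O[Si](CC)(CC)CC)CC[C@H]2CC(=O)C(P(=O)(OCC)OCC)C[C@]12C
F5 | step 1 | dithiolane: 1 with the enone carbonyl C8 as 1,3-dithiolane | C[C@]12CCC3(SCCS3)C=C1CCC2=O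
F6 | step 1 | ethylidene dithiolane: 3 with C8 as 1,3-dithiolane | C/C=C1/CCC2=CC3(SCCS3)CC[C@]12C
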